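Spare E is 0.0300 M, the charge of E less the charge of G, and I built my reckoning on that difference.

| flask | G | Z | E | time | remark |
|---|---|---|---|---|---|
| winter | 0.30 M | 0.240 M (fed, over 50.0 min) | 0.330 M | 50 min | a stirred flask in which Z is dosed at a steady rate over 50.0 min without added volume, worked up at 50 min |
| noon | 0.30 M | 0.240 M | 0.330 M | 50 min | everything together in a closed stirred flask, run for 50 min |
| dawn | 0.30 M | 0.240 M | 0.330 M |  | one stirred flow tank at steady state, fed with the mixture as stated, mean residence time 50 min |
| midnight | 0.30 M | 0.240 M | 0.330 M (fed, over 50.0 min) | 50 min | all but E at the start; E goes in evenly over 50.0 min, the run ends at 50 min |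

    L → J (k1 = 0.0081 min⁻¹)
    E + L ⇌ E.L, settled at all times (K2 = 1.4 M⁻¹)
    G.E + E.Z → L (k3 = 0.47 M⁻¹ min⁻¹)
    E + Z → E.Z (k4 = 0.14 M⁻¹ min⁻¹)
    G + E → G.E (k5 = 1.6 M⁻¹ min⁻¹)

1. the set-up with the highest amount of G.E at the outlet or at the end, in percent of the G put in ("none" if the first two lie within 2 percentage points) (winter / noon / dawn / midnight / none)
2. amount of G.E at the outlet or at the end, in percent of the G put in, winter
3. amount of G.E at the outlet or at the end, in percent of the G put in, noon
4. amount of G.E at the outlet or at the end, in percent of the G put in, dawn
5. amount of G.E at the outlet or at the end, in percent of the G put in, midnight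

- amounts and yields of L count E.L too
- the stated concentrations are those of everything mixed, before any reaction; amounts are the same in each set-up
- the feed brings no volume worth counting
- run time (winter): 50 min

I ranked the clocks from fastest to slowest. With noon's charges, G has a half-life of 1.3 min against E, while E has a half-life of 21 min against Z, so I let G fill to G.E first. Next, E.Z meeting G.E at the charged level of G has a half-life of 4.92 min, well inside the dosing time, so I treated E.Z as a quasi-steady intermediate: each one made removes a G.E soon after. Slowest, free L turns to J with a half-life of 86 min, and that touches no G.E.

The winter flask therefore looked to me like G.E and spare E, with Z dripping in. I replaced the rising Z by its mean, 0.120 M, and E by the spare. That gave the side-loss budget Λ, my estimate of the fraction of G.E lost over the dose, equal to k4 times spare E times mean Z times the dosing time, divided by the charge of G: 8.40 %. It fits under the spare, 10.0 % of G, so I expected winter G.E near 91.6 %.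

At noon Z stands whole from the start, so Λ, with E still held at the spare, became 16.8 %, which exceeds the spare. Each L costs a G.E and a further E, so counting E gave G.E near 76.4 %. I left dawn and midnight unreckoned.

The forecast named winter, with winter 90.5 % (87 % to 93 %), noon 76 %, dawn 62 % and midnight 74 %, reasoning that “dosing Z slowly lets G take E first and keeps the Z side-route small”. Its winter figure stood 1.1 percentage points below mine.

The simulation put winter first: winter 92.0 %, noon 76.8 %, dawn 62.3 %, midnight 75.2 %. In winter G.E stood at 93.4 % by 25.0 min, with G down to 4.37 %, while E + Z → E.Z had 14 % of its turnover up to 50.0 min behind it at 10.0 min and half at 26.7 min; E fell to 4.02 % of its charge by 50.0 min. L, with E.L counted in it, and J together held 6.17 % of G at that time, against Λ of 8.40 %. Winter's answer moved 5 points with E at 0.278 M or 0.395 M, the other amounts and the time held. The winter flask with 0.060 M of Z had Λ of 2.10 %, and it ended with L at 1.66 %, J at 0.246 % and G.E at 97.0 %.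

The numbers were drawn at random within sensible limits, and the outcome is calculated.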